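The constants give J two partners: Z at 84.5 M⁻¹ min⁻¹, counting both sites, and the mono adducts at 44.7 M⁻¹ min⁻¹, the mean weighted by the 60.1 % of first additions that land on E. Their ratio is 0.529: this is σ, the selectivity factor, the pull of the mono adducts on J per unit concentration against the pull of Z.

| setting | south-west | north | south-east | east |
|---|---|---|---|---|
| Z | 10 mM (fed, over 30 min) | 10 mM | 10 mM (fed, over 30 min) | 10 mM |
| J | 9.00 mM | 9.00 mM | 9.00 mM | 9.00 mM (fed, over 30 min) |
| temperature | 90 °C | 90 °C |  | 90 °C |
| time | 40 min | 40 min | 40 min | 40 min |
| remark | all else is in the flask from the start; the feed brings no volume worth counting | everything together at the start | the addition at 70 °C, then warmed to 90 °C; the feed brings no volume worth counting | all else is in the flask from the start; the feed brings no volume worth counting |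

    Z + J → D + L (k1 = 33.7 M⁻¹ min⁻¹, Ea1 = 54.0 kJ mol⁻¹)
    E ⇌ X (K2 = 2.3, k2 = 0.0634 min⁻¹, Ea2 = 99.0 kJ mol⁻¹, ΔH2 = 33.0 kJ mol⁻¹)
    J + E → G + L (k3 = 24.6 M⁻¹ min⁻¹, Ea3 = 61.0 kJ mol⁻¹)
    Z + J → E + L (k4 = 50.8 M⁻¹ min⁻¹, Ea4 = 66.0 kJ mol⁻¹)
    J + D → G + L (k5 = 74.9 M⁻¹ min⁻¹, Ea5 = 41.0 kJ mol⁻¹)
    (constants at 90 °C)

- all constants are for 90 °C and move with temperature by the activation energies and enthalpies

* the flask with the highest amount of G, in percent of the Z charged ("all alike" if they lie within 1.5 percentage points) (south-west / north / south-east / east / all alike)
* final G, as a percentage of the Z charged, in south-west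
* final G, as a percentage of the Z charged, in north
* final G, as a percentage of the Z charged, in south-east
* final G, as a percentage of the Z charged, in east

Note for the bench. J is the limiting reagent, 9.00 mM against 10 mM of Z, and L counts J used, one for one. In north and east, Z stands in the flask from the start, and J goes on to G against going on to Z in the rate ratio σ[mono]/[Z]. Summed with Z taken as barely depleted, and the drain of E to X left aside, that gives G, as a fraction of Z charged, from x = 0.900, the J charged per Z charged. In common logarithms:

lg G = lg σ + lg x + lg x − lg 2

lg G = −0.277 + −0.0458 + −0.0458 − 0.301 = −0.669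

G in north: 21.4 %; G in east: 21.4 %

This x is a stretch for that sum. In south-west, Z enters a flask of J, and its half-life against J as charged, 0.911 min, is shorter than the feed of 30 min. So this reckoning expects [Z] to stay low while J lasts, and σ[mono]/[Z] to stand high. Each Z that goes to G takes two J, so the charge of J caps G in south-west at 45.0 % of the Z charged. The feed in south-west keeps its pace: that ratio lives on low [Z].

The forecast puts south-west first, with 35 % there, 19 % in north, 32 % in south-east and 16 % in east, on the ground that “feeding Z slowly into excess J pushes the mono adducts on to G”. Unlike this reckoning, it separates north from east and south-west from south-east.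

The flasks give 30.9 % in south-west, 19.7 % in north, 27.4 % in south-east and 18.4 % in east, so south-west leads, and the forecast holds on each count.

For the bench, the order of addition is worth 13 percentage points of G between south-west and east. The run without J + E → G + L shrinks that gap to 5.9 points: the second addition on E is the largest single effect, not the whole gap. The reckoned north stands 1.7 points above its flask.

In the neighbour of east with 40 mM of Z, x falls to 0.225, so lg G = −1.87 and σ gives 1.34 % of the Z charged. That flask gives 1.17 %.

The constants used here are made up; what happens was integrated by code.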